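**Retrosynthetic overview**

1. Target 37 ← desilylation, allylic hydroxylation at C15, esterification of the 8α-hydroxyl with the (Z)-acid 33, and α-methylenation of the trans-lactone 22.
2. 22 ← one-pot [3+3] union of iodide 10 (C9–C10–C5 with the vinyl group, C14 and the C3/C4/C15 unit) and formyl silyl-lactol 17 (C8–C7–C6 with C11/C12): C9–C8 by alkyllithium addition, an O6→O8 silyl relay, then C5–C6 by carbonyl-ene. The cyclohexane is closed first; the γ-lactone follows on work-up.
3. Enabling feature: C6 and C8, the two oxygen-bearing ring carbons on either side of C7, are the ends of a masked 2-substituted malondialdehyde (one a free CHO, the other a silyl lactol tied to C12). C9 is a CH2 on the quaternary C10, and C5 is allylic to C4=C3, the footprint of an ene reaction of an isopropylidene group.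
4. 10 ← asymmetric epoxidation of dienol 3 and a stereospecific 1,2-siloxymethyl shift (sets C10); 17 ← auxiliary-controlled conjugate addition to the menthyloxy butenolide 13 (sets C7).

Key step: step 14

Remark: atoms are numbered as in elemanes (C1=C2 vinyl on C10; ring C5–C10; C4(=C3)–C15 on C5; C11(=C13)–C12 on C7; C14 on C10), and α is the face of H5. But-2-yne-1,4-diol, 5-hydroxyfuran-2(5H)-one, (+)-menthol and crotonaldehyde are taken as purchasable.

**Fragment with C10 (steps 1–8)**

Step 1
Reactants: 1 but-2-yne-1,4-diol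
Product: 2 4-[(tert-butyldimethylsilyl)oxy]but-2-yn-1-ol
Conditions: NaH (1.0 equiv), THF, 0 °C; TBSCl (1.0 equiv), 0 °C → rt
Reagents that add atoms: tert-butyldimethylsilyl chloride, C[Si](C)(Cl)C(C)(C)C
Why: O-silylation of the symmetrical diol through its sparingly soluble monosodium alkoxide should favour the mono ether; no stereocentre is involved.

Step 2
Reactants: 2 4-[(tert-butyldimethylsilyl)oxy]but-2-yn-1-ol
Product: 3 (2E)-4-[(tert-butyldimethylsilyl)oxy]-2-ethenylbut-2-en-1-ol
Conditions: CH2=CHMgBr (3.5 equiv), CuI (10 mol %), THF, 0 → 50 °C; aq. NH4Cl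
Reagents that add atoms: vinylmagnesium bromide, C=C[Mg]Br
Why: Hydroxyl-directed anti-carbomagnesiation of a propargylic alcohol puts the vinyl group on the alkyne carbon next to the carbinol through a five-membered magnesium chelate, so protonation should give the E trisubstituted alkene.

Step 3
Reactants: 3 (2E)-4-[(tert-butyldimethylsilyl)oxy]-2-ethenylbut-2-en-1-ol
Product: 4 [(2R,3R)-3-{[(tert-butyldimethylsilyl)oxy]methyl}-2-ethenyloxiran-2-yl]methanol
Conditions: Ti(OiPr)4 (10 mol %), D-(−)-diethyl tartrate (12 mol %), t-BuOOH, 4 Å molecular sieves, CH2Cl2, −20 °C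
Reagents that add atoms: tert-butyl hydroperoxide, CC(C)(C)OO
Why: Sharpless asymmetric epoxidation is specific for the allylic-alcohol double bond (the vinyl group is homoallylic and monosubstituted), and the D-(−)-tartrate ligand should deliver oxygen to the face that gives the 2R,3R epoxide.

Step 4
Reactants: 4 [(2R,3R)-3-{[(tert-butyldimethylsilyl)oxy]methyl}-2-ethenyloxiran-2-yl]methanol
Product: 5 tert-butyl{[(2R,3R)-3-ethenyl-3-{[(triethylsilyl)oxy]methyl}oxiran-2-yl]methoxy}dimethylsilane
Conditions: Et3SiCl, imidazole, CH2Cl2, 0 °C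
Reagents that add atoms: chlorotriethylsilane, CC[Si](Cl)(CC)CC
Why: Silylation under imidazole buffering protects the primary alcohol without Payne rearrangement or opening of the vinyl epoxide; the stereocentres are untouched.

Step 5
Reactants: 5 tert-butyl{[(2R,3R)-3-ethenyl-3-{[(triethylsilyl)oxy]methyl}oxiran-2-yl]methoxy}dimethylsilane
Product: 6 (2R)-2-{[(tert-butyldimethylsilyl)oxy]methyl}-2-{[(triethylsilyl)oxy]methyl}but-3-enal
Conditions: MeAl(OAr)2 (Ar = 4-bromo-2,6-di-tert-butylphenyl; 20 mol %), CH2Cl2, −78 → −20 °C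
Reagents that add atoms: none
Why: In this organoaluminium-promoted rearrangement of an epoxy silyl ether (semipinacol-type 1,2-shift) the bulky Lewis acid opens the epoxide at the tertiary allylic carbon and the siloxymethyl group on the neighbouring carbon shifts anti to the departing oxygen, so the epoxide configuration is carried with inversion to the new quaternary carbon (future C10) and the former epoxide CH becomes the aldehyde.

Step 6
Reactants: 6 (2R)-2-{[(tert-butyldimethylsilyl)oxy]methyl}-2-{[(triethylsilyl)oxy]methyl}but-3-enal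
Product: 7 tert-butyl{[(2R)-2-ethenyl-4-methyl-2-{[(triethylsilyl)oxy]methyl}pent-3-en-1-yl]oxy}dimethylsilane
Conditions: [Ph3PCH(CH3)2]I, n-BuLi, THF, 0 °C; then 6, 0 °C → rt
Reagents that add atoms: isopropyltriphenylphosphonium iodide, CC(C)[P+](c1ccccc1)(c1ccccc1)c1ccccc1.[I-]
Why: Wittig olefination of the non-enolisable aldehyde with the unstabilised isopropylidene ylide gives an alkene with two equal methyl groups, so no alkene geometry and no new stereocentre arise and the quaternary centre cannot epimerise.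

Step 7
Reactants: 7 tert-butyl{[(2R)-2-ethenyl-4-methyl-2-{[(triethylsilyl)oxy]methyl}pent-3-en-1-yl]oxy}dimethylsilane
Product: 8 (2R)-2-{[(tert-butyldimethylsilyl)oxy]methyl}-2-ethenyl-4-methylpent-3-en-1-ol
Conditions: PPTS (10 mol %), MeOH/CH2Cl2, 0 °C
Reagents that add atoms: none
Why: Acid-catalysed methanolysis cleaves a primary triethylsilyl ether much faster than the tert-butyldimethylsilyl ether on the twin CH2O arm, which should free only the future C9 hydroxyl.

Step 8
Reactants: 8 (2R)-2-{[(tert-butyldimethylsilyl)oxy]methyl}-2-ethenyl-4-methylpent-3-en-1-ol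
Product: 10 tert-butyl{[(2S)-2-ethenyl-2-(iodomethyl)-4-methylpent-3-en-1-yl]oxy}dimethylsilane, via neopentyl triflate 9 (not isolated)
Conditions: Tf2O, 2,6-lutidine, CH2Cl2, −78 °C; NaI, acetone, 0 °C → rt
Reagents that add atoms: sodium iodide, [Na+].[I-]
Why: SN2 displacement at a neopentyl-type carbon needs the triflate leaving group, which iodide should displace at or below room temperature before ionisation with participation of the neighbouring alkenes can compete; the quaternary centre is not touched.

**Fragment with C7 (steps 9–13)**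

Step 9
Reactants: 11 5-hydroxyfuran-2(5H)-one; 12 (+)-menthol [(1S,2R,5S)-5-methyl-2-(propan-2-yl)cyclohexan-1-ol]
Product: 13 (5S)-5-{[(1S,2R,5S)-5-methyl-2-(propan-2-yl)cyclohexyl]oxy}furan-2(5H)-one
Conditions: camphorsulfonic acid (cat.), benzene, reflux (Dean–Stark); crystallisation from hexane, mother liquor re-equilibrated with acid
Reagents that add atoms: none
Why: Acid-catalysed acetalisation gives both acetal epimers, which interconvert under the acid, and crystallisation of the 5S epimer of the (+)-menthyl series should funnel the material into one diastereomer (crystallisation-induced enrichment).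

Step 10
Reactants: 13 (5S)-5-{[(1S,2R,5S)-5-methyl-2-(propan-2-yl)cyclohexyl]oxy}furan-2(5H)-one
Product: 14 (4R,5S)-4-ethenyl-5-{[(1S,2R,5S)-5-methyl-2-(propan-2-yl)cyclohexyl]oxy}oxolan-2-one
Conditions: CH2=CHMgBr, CuBr·SMe2 (10 mol %), THF, −78 °C; aq. NH4Cl
Reagents that add atoms: vinylmagnesium bromide, C=C[Mg]Br
Why: Copper-catalysed conjugate addition to the butenolide takes place anti to the bulky menthyloxy group on the neighbouring carbon, which sets the future C7 (4R) in the trans-disubstituted lactone.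

Step 11
Reactants: 14 (4R,5S)-4-ethenyl-5-{[(1S,2R,5S)-5-methyl-2-(propan-2-yl)cyclohexyl]oxy}oxolan-2-one
Product: 15 (4R)-4-ethenyl-5-hydroxyoxolan-2-one (lactol, both C5 epimers)
Conditions: 2 M HCl, 1,4-dioxane, 40 °C
Reagents that add atoms: water, O
Why: Acid hydrolysis of the lactone acetal (a pseudo-ester) releases the auxiliary and leaves the cyclic lactol, in which C7 is not alpha to a free carbonyl group and should therefore keep its configuration.

Step 12
Reactants: 15 (4R)-4-ethenyl-5-hydroxyoxolan-2-one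
Product: 16 (4R,5R)-4-ethenyl-5-[(triethylsilyl)oxy]oxolan-2-one (trans anomer drawn; the cis anomer is equally usable)
Conditions: Et3SiCl, imidazole, CH2Cl2, 0 °C
Reagents that add atoms: chlorotriethylsilane, CC[Si](Cl)(CC)CC
Why: O-silylation of the lactol hydroxyl should give mainly the trans silyl acetal, and the configuration of this carbon is of no consequence because it becomes a formyl carbon in step 14.

Step 13
Reactants: 16 (4R,5R)-4-ethenyl-5-[(triethylsilyl)oxy]oxolan-2-one
Product: 17 (2R,3R)-5-oxo-2-[(triethylsilyl)oxy]oxolane-3-carbaldehyde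
Conditions: O3, CH2Cl2, −78 °C; PPh3
Reagents that add atoms: ozone, [O-][O+]=O
Why: Ozonolysis with reductive work-up cleaves the only alkene under neutral conditions, and the trans silyl acetal next to C7 keeps the formyl-bearing centre from epimerising.

**Union and ring closure**

Step 14
Reactants: 10 tert-butyl{[(2S)-2-ethenyl-2-(iodomethyl)-4-methylpent-3-en-1-yl]oxy}dimethylsilane; 17 (2R,3R)-5-oxo-2-[(triethylsilyl)oxy]oxolane-3-carbaldehyde
Product: 22 14-(tert-butyldimethylsilyloxy)-8α-(triethylsilyloxy)-13-norelema-1,3-dien-12,6α-olide (5α-H; 6β-H; 7α-H; 8β-H; 10β-CH2OSi; trans-fused lactone), via alkyllithium 18 (not isolated), via lithium alkoxide 19 (not isolated), via aldehyde carboxylate 20 (not isolated), via hydroxy acid 21 (not isolated)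
Conditions: 10, t-BuLi (2.05 equiv), Et2O/pentane, −78 °C; cannulated into 17 (1.2 equiv), Et2O, −78 °C, then → −20 °C; CH2Cl2, Me2AlCl (4 equiv), −78 → 0 °C; 1 M HCl; PPTS (cat.), PhMe, 50 °C
Reagents that add atoms: none
Why: Proposed new method: iodine–lithium exchange turns 10 into the alkyllithium 18, which adds to the free formyl group of 17 (C9–C8 bond), and the lithium alkoxide 19 then takes the triethylsilyl group from the neighbouring lactol oxygen through a six-membered silicate, so that the lactol alkoxide collapses to the carboxylate aldehyde 20 and C6 is unmasked only after C8 has reacted and O8 has been protected. Me2AlCl then closes the cyclohexane by a type 1 intramolecular carbonyl-ene reaction (6-exo-trig at the formyl group, bond from C5 of the isopropylidene alkene to C6, hydrogen from either of its two equal methyl groups), which makes the C5–C6 bond and the isopropenyl group in one event, and the acidic work-up lactonises the hydroxy acid 21 to the trans-fused γ-lactone (5-exo-trig acyl substitution). The closest known reaction types are the base-induced 1,3-diol-type O→O silyl migration used in anion relay sequences and the Lewis-acid-promoted ene cyclisation of citronellal-type aldehydes to isopulegol-type alcohols; what is new is their coupling through a pseudo-acid silyl ether. C8 is set in the addition step by Felkin–Anh attack anti to the acetal-bearing ring carbon of 17, which corresponds to the 8α-oxygen, and C5 and C6 are set in the chair transition state of the ene reaction, in which the C7 acetic acid arm, the C8 silyloxy group, the forming hydroxyl and the forming isopropenyl group are all equatorial while the fixed C10 centre carries CH2OTBS axial and vinyl equatorial. The step needs attack of 18 on the aldehyde and not on the lactone carbonyl (rate difference at −78 °C and inverse addition), silyl transfer rather than attack of the alkoxide on the lactone carbonyl (that path would pass through a strained bicyclo[2.2.1] tetrahedral intermediate) and ring closure by the trisubstituted alkene rather than the vinyl group (the latter is a poor ene and would give a four-membered ring).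

**Completion**

Step 15
Reactants: 22 14-(tert-butyldimethylsilyloxy)-8α-(triethylsilyloxy)-13-norelema-1,3-dien-12,6α-olide
Product: 25 14-(tert-butyldimethylsilyloxy)-8α-(triethylsilyloxy)elema-1,3,11(13)-trien-12,6α-olide, via Mannich base 23 (not isolated), via trimethylammonium iodide 24 (not isolated)
Conditions: LiN(iPr)2, THF, −78 °C; CH2=NMe2+ I−, −78 → 0 °C; MeI, MeOH, rt; aq. NaHCO3, CH2Cl2
Reagents that add atoms: N,N-dimethylmethyleneiminium iodide (Eschenmoser's salt), C=[N+](C)C.[I-]
Why: Mannich reaction of the lactone enolate followed by quaternisation and Hofmann-type elimination is the standard α-methylenation of γ-lactones; the new C11 centre of the Mannich base is erased in the elimination and no other centre is alpha to a carbonyl group.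

Step 16
Reactants: 25 14-(tert-butyldimethylsilyloxy)-8α-(triethylsilyloxy)elema-1,3,11(13)-trien-12,6α-olide
Product: 26 14-(tert-butyldimethylsilyloxy)-8α-hydroxyelema-1,3,11(13)-trien-12,6α-olide
Conditions: PPTS (20 mol %), MeOH/CH2Cl2, 0 °C
Reagents that add atoms: none
Why: Acid-catalysed methanolysis should remove the secondary triethylsilyl ether in the presence of the primary tert-butyldimethylsilyl ether, under conditions too mild for lactone migration or conjugate addition to the α-methylene lactone.

Step 17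
Reactants: 27 (E)-but-2-enal (crotonaldehyde)
Product: 29 (2Z)-2-bromobut-2-enal, via 2,3-dibromobutanal 28 (not isolated)
Conditions: Br2, CH2Cl2, 0 °C; Et3N, 0 °C → rt
Reagents that add atoms: bromine, BrBr
Why: Bromine addition followed by base-induced loss of HBr through the enolate (bromination–dehydrobromination) should give the more stable Z α-bromo enal, with bromine cis to the methyl group.

Step 18
Reactants: 29 (2Z)-2-bromobut-2-enal
Product: 30 (2Z)-2-bromobut-2-en-1-ol
Conditions: NaBH4, CeCl3·7H2O, MeOH, 0 °C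
Reagents that add atoms: none
Why: Luche reduction gives 1,2-reduction only, so the alkene and its geometry are kept.

Step 19
Reactants: 30 (2Z)-2-bromobut-2-en-1-ol
Product: 31 {[(2Z)-2-bromobut-2-en-1-yl]oxy}(tert-butyl)dimethylsilane
Conditions: TBSCl, imidazole, CH2Cl2, rt
Reagents that add atoms: tert-butyldimethylsilyl chloride, C[Si](C)(Cl)C(C)(C)C
Why: Standard silylation protects the hydroxyl before the halogen–metal exchange; no stereo-element is touched.

Step 20
Reactants: 31 {[(2Z)-2-bromobut-2-en-1-yl]oxy}(tert-butyl)dimethylsilane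
Product: 33 (2Z)-2-{[(tert-butyldimethylsilyl)oxy]methyl}but-2-enoic acid, via vinyllithium 32 (not isolated)
Conditions: t-BuLi (2.1 equiv), Et2O, −78 °C; CO2; aq. HCl to pH 3
Reagents that add atoms: carbon dioxide, O=C=O
Why: Bromine–lithium exchange of a vinyl bromide and carboxylation of the vinyllithium both go with retention, so the carboxyl group takes the place of bromine cis to the methyl group, which is the Z (angelate-type) geometry of the target side chain.

Step 21
Reactants: 26 14-(tert-butyldimethylsilyloxy)-8α-hydroxyelema-1,3,11(13)-trien-12,6α-olide; 33 (2Z)-2-{[(tert-butyldimethylsilyl)oxy]methyl}but-2-enoic acid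
Product: 35 8α-[(2Z)-2-{[(tert-butyldimethylsilyl)oxy]methyl}but-2-enoyloxy]-14-(tert-butyldimethylsilyloxy)elema-1,3,11(13)-trien-12,6α-olide, via mixed anhydride 34 (not isolated)
Conditions: 33, 2,4,6-trichlorobenzoyl chloride, Et3N, THF, rt; then 26, DMAP, PhMe, rt
Reagents that add atoms: none
Why: Yamaguchi esterification acylates the equatorial 8α-hydroxyl through the mixed anhydride and is the method least prone to Z→E isomerisation of angelate-type acids; no stereocentre is touched.

Step 22
Reactants: 35 8α-[(2Z)-2-{[(tert-butyldimethylsilyl)oxy]methyl}but-2-enoyloxy]-14-(tert-butyldimethylsilyloxy)elema-1,3,11(13)-trien-12,6α-olide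
Product: 36 the 15-hydroxy derivative of 35
Conditions: SeO2 (30 mol %), t-BuOOH, salicylic acid (10 mol %), CH2Cl2, rt
Reagents that add atoms: tert-butyl hydroperoxide, CC(C)(C)OO
Why: SeO2-catalysed allylic hydroxylation (ene reaction then [2,3]-sigmatropic shift) should take place at the isopropenyl group, the only electron-rich alkene with allylic hydrogens, and on its methyl group rather than at the hindered ring C–H; the vinyl group has no allylic hydrogen and the two acrylate-type alkenes are deactivated.

Step 23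
Reactants: 36 the 15-hydroxy derivative of 35
Product: 37 target, 8α-[(2Z)-2-(hydroxymethyl)but-2-enoyloxy]-14,15-dihydroxyelema-1,3,11(13)-trien-12,6α-olide (5S,6R,7R,8S,10R)
Conditions: HF·pyridine, pyridine, THF, 0 °C → rt
Reagents that add atoms: none
Why: Fluoride-assisted desilylation under mildly acidic conditions removes both primary silyl ethers without conjugate addition to the α-methylene lactone, acyl migration or ester cleavage.

**Compound list**

1 | but-2-yne-1,4-diol | OCC#CCO | starting material
2 | 4-[(tert-butyldimethylsilyl)oxy]but-2-yn-1-ol | OCC#CCO[Si](C)(C)C(C)(C)C | intermediate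
3 | (2E)-4-[(tert-butyldimethylsilyl)oxy]-2-ethenylbut-2-en-1-ol | C=C/C(CO)=C\CO[Si](C)(C)C(C)(C)C | intermediate
4 | [(2R,3R)-3-{[(tert-butyldimethylsilyl)oxy]methyl}-2-ethenyloxiran-2-yl]methanol | C=C[C@]1(CO)O[C@@H]1CO[Si](C)(C)C(C)(C)C | intermediate
5 | tert-butyl{[(2R,3R)-3-ethenyl-3-{[(triethylsilyl)oxy]methyl}oxiran-2-yl]methoxy}dimethylsilane | C=C[C@]1(CO[Si](CC)(CC)CC)O[C@@H]1CO[Si](C)(C)C(C)(C)C | intermediate
6 | (2R)-2-{[(tert-butyldimethylsilyl)oxy]methyl}-2-{[(triethylsilyl)oxy]methyl}but-3-enal | C=C[C@](C=O)(CO[Si](C)(C)C(C)(C)C)CO[Si](CC)(CC)CC | intermediate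
7 | tert-butyl{[(2R)-2-ethenyl-4-methyl-2-{[(triethylsilyl)oxy]methyl}pent-3-en-1-yl]oxy}dimethylsilane | C=C[C@](C=C(C)C)(CO[Si](C)(C)C(C)(C)C)CO[Si](CC)(CC)CC | intermediate
8 | (2R)-2-{[(tert-butyldimethylsilyl)oxy]methyl}-2-ethenyl-4-methylpent-3-en-1-ol | C=C[C@](C=C(C)C)(CO[Si](C)(C)C(C)(C)C)CO | intermediate
9 | (2S)-2-{[(tert-butyldimethylsilyl)oxy]methyl}-2-ethenyl-4-methylpent-3-en-1-yl trifluoromethanesulfonate | C=C[C@](C=C(C)C)(CO[Si](C)(C)C(C)(C)C)COS(=O)(=O)C(F)(F)F | intermediate
10 | tert-butyl{[(2S)-2-ethenyl-2-(iodomethyl)-4-methylpent-3-en-1-yl]oxy}dimethylsilane | C=C[C@](C=C(C)C)(CO[Si](C)(C)C(C)(C)C)CI | intermediate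
11 | 5-hydroxyfuran-2(5H)-one (racemic) | O=C1C=CC(O)O1 | starting material
12 | (+)-menthol, (1S,2R,5S)-5-methyl-2-(propan-2-yl)cyclohexan-1-ol | O[C@H]1C[C@@H](C)CC[C@@H]1C(C)C | starting material
13 | (5S)-5-{[(1S,2R,5S)-5-methyl-2-(propan-2-yl)cyclohexyl]oxy}furan-2(5H)-one | O=C1C=C[C@H](O1)O[C@H]2C[C@@H](C)CC[C@@H]2C(C)C | intermediate
14 | (4R,5S)-4-ethenyl-5-{[(1S,2R,5S)-5-methyl-2-(propan-2-yl)cyclohexyl]oxy}oxolan-2-one | C=C[C@H]1CC(=O)O[C@@H]1O[C@H]2C[C@@H](C)CC[C@@H]2C(C)C | intermediate
15 | (4R)-4-ethenyl-5-hydroxyoxolan-2-one (both C5 epimers) | C=C[C@H]1CC(=O)OC1O | intermediate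
16 | (4R,5R)-4-ethenyl-5-[(triethylsilyl)oxy]oxolan-2-one | C=C[C@H]1CC(=O)O[C@@H]1O[Si](CC)(CC)CC | intermediate
17 | (2R,3R)-5-oxo-2-[(triethylsilyl)oxy]oxolane-3-carbaldehyde | O=C[C@H]1CC(=O)O[C@@H]1O[Si](CC)(CC)CC | intermediate
18 | alkyllithium from 10 (lithium in place of iodine, C10 unchanged) | C=C[C@](C=C(C)C)(CO[Si](C)(C)C(C)(C)C)C[Li] | intermediate
19 | lithium alkoxide of the C8 carbinol from 18 and 17 (8α-O, 7α-H, silyl lactol intact) | C=C[C@](C=C(C)C)(CO[Si](C)(C)C(C)(C)C)C[C@H](O[Li])[C@H]1CC(=O)O[C@@H]1O[Si](CC)(CC)CC | intermediate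
20 | open-chain lithium carboxylate aldehyde (C6 formyl, C8 triethylsilyl ether, C12 carboxylate; C7, C8, C10 as in 22) | C=C[C@](C=C(C)C)(CO[Si](C)(C)C(C)(C)C)C[C@H](O[Si](CC)(CC)CC)[C@H](C=O)CC(=O)O[Li] | intermediate
21 | 6α-hydroxy-14-(tert-butyldimethylsilyloxy)-8α-(triethylsilyloxy)-13-norelema-1,3-dien-12-oic acid (all ring substituents equatorial except axial C14) | C=C[C@]1(CO[Si](C)(C)C(C)(C)C)C[C@H](O[Si](CC)(CC)CC)[C@@H](CC(=O)O)[C@H](O)[C@H]1C(=C)C | intermediate
22 | 14-(tert-butyldimethylsilyloxy)-8α-(triethylsilyloxy)-13-norelema-1,3-dien-12,6α-olide | C=C[C@]1(CO[Si](C)(C)C(C)(C)C)C[C@H](O[Si](CC)(CC)CC)[C@H]2CC(=O)O[C@@H]2[C@H]1C(=C)C | intermediate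
23 | 11α-(dimethylaminomethyl) derivative of 22 (expected epimer; either converges) | C=C[C@]1(CO[Si](C)(C)C(C)(C)C)C[C@H](O[Si](CC)(CC)CC)[C@H]2[C@H](CN(C)C)C(=O)O[C@@H]2[C@H]1C(=C)C | intermediate
24 | trimethylammonium iodide of 23 | C=C[C@]1(CO[Si](C)(C)C(C)(C)C)C[C@H](O[Si](CC)(CC)CC)[C@H]2[C@H](C[N+](C)(C)C)C(=O)O[C@@H]2[C@H]1C(=C)C.[I-] | intermediate
25 | 14-(tert-butyldimethylsilyloxy)-8α-(triethylsilyloxy)elema-1,3,11(13)-trien-12,6α-olide | C=C[C@]1(CO[Si](C)(C)C(C)(C)C)C[C@H](O[Si](CC)(CC)CC)[C@H]2C(=C)C(=O)O[C@@H]2[C@H]1C(=C)C | intermediate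
26 | 14-(tert-butyldimethylsilyloxy)-8α-hydroxyelema-1,3,11(13)-trien-12,6α-olide | C=C[C@]1(CO[Si](C)(C)C(C)(C)C)C[C@H](O)[C@H]2C(=C)C(=O)O[C@@H]2[C@H]1C(=C)C | intermediate
27 | (E)-but-2-enal | C/C=C/C=O | starting material
28 | 2,3-dibromobutanal (racemic anti-addition product) | CC(Br)C(Br)C=O | intermediate
29 | (2Z)-2-bromobut-2-enal | C/C=C(\Br)C=O | intermediate
30 | (2Z)-2-bromobut-2-en-1-ol | C/C=C(\Br)CO | intermediate
31 | {[(2Z)-2-bromobut-2-en-1-yl]oxy}(tert-butyl)dimethylsilane | C/C=C(\Br)CO[Si](C)(C)C(C)(C)C | intermediate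
32 | vinyllithium from 31 (lithium cis to the methyl group) | C/C=C(\[Li])CO[Si](C)(C)C(C)(C)C | intermediate
33 | (2Z)-2-{[(tert-butyldimethylsilyl)oxy]methyl}but-2-enoic acid | C/C=C(\C(O)=O)CO[Si](C)(C)C(C)(C)C | intermediate
34 | mixed anhydride of 33 with 2,4,6-trichlorobenzoic acid | C/C=C(\C(=O)OC(=O)c1c(Cl)cc(Cl)cc1Cl)CO[Si](C)(C)C(C)(C)C | intermediate
35 | 8α-[(2Z)-2-{[(tert-butyldimethylsilyl)oxy]methyl}but-2-enoyloxy]-14-(tert-butyldimethylsilyloxy)elema-1,3,11(13)-trien-12,6α-olide | C=C[C@]1(CO[Si](C)(C)C(C)(C)C)C[C@H](OC(=O)/C(=C\C)CO[Si](C)(C)C(C)(C)C)[C@H]2C(=C)C(=O)O[C@@H]2[C@H]1C(=C)C | intermediate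
36 | 15-hydroxy derivative of 35 | C=C[C@]1(CO[Si](C)(C)C(C)(C)C)C[C@H](OC(=O)/C(=C\C)CO[Si](C)(C)C(C)(C)C)[C@H]2C(=C)C(=O)O[C@@H]2[C@H]1C(=C)CO | intermediate
37 | 8α-[(2Z)-2-(hydroxymethyl)but-2-enoyloxy]-14,15-dihydroxyelema-1,3,11(13)-trien-12,6α-olide | C=C[C@]1(CO)C[C@H](OC(=O)/C(=C\C)CO)[C@H]2C(=C)C(=O)O[C@@H]2[C@H]1C(=C)CO | target

**Totals**

Total step count: 23.
Longest linear sequence: 14 steps (steps 1–8, 14–16, 21–23).

**Steps most likely to fail**

1. Step 14. The alkoxide may attack the lactone carbonyl faster than it takes the silyl group (which would move the lactone to O8), or the ene closure may stall in the ether- and carboxylate-containing medium. The fallback makes the two bonds in separate, known operations; it sets out from 14 and 10 and returns at 22. Ozonolysis of 14 (O3; PPh3) should give (2S,3R)-2-(menthyloxy)-5-oxooxolane-3-carbaldehyde F1. Addition of 18 (from 10 as in step 14) at −78 °C with a cold acetic acid quench should give the Felkin alcohol F2. Silylation (Et3SiCl, imidazole) should give the triethylsilyl ether F3. Methanolysis of the pseudo-ester (NaOMe, MeOH, 0 °C; loss of menthol) should give the aldehyde methyl ester F4. Me2AlCl in CH2Cl2 (carbonyl-ene reaction on an isolated aldehyde) should give the hydroxy ester F5, which lactonises with PPTS in toluene to 22.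

2. Step 11. The configuration at C7 may erode through ring–chain tautomerism of the lactol to the α-vinyl aldehyde, followed by enolisation and migration of the double bond into conjugation. The fallback avoids the free lactol; it sets out from 14 and returns at 22. Acetolysis of 14 (Ac2O, cat. H2SO4, 0 °C) exchanges the menthyloxy group for acetoxy without opening the ring and should give the acetoxy lactone F6. Ozonolysis should give the acetoxy aldehyde F7, which takes the place of 17 in step 14; the alkoxide then takes the acetyl group by 1,3-O→O acyl migration and the sequence should give the 8-acetate F8. Mild methanolysis (K2CO3, MeOH, 0 °C) should give the alcohol F9, and silylation (Et3SiCl, imidazole) gives 22.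

3. Step 22. Over-oxidation to the enal and competing oxidation at the allylic C5–H may lower the yield. The fallback brings the oxygen in by substitution; it sets out from 35 and returns at 36. Ene-type chlorination of 35 with Ca(OCl)2 and solid CO2 in CH2Cl2/H2O, selective for the electron-rich isopropenyl group, should give the allylic chloride F10. Silver-assisted hydrolysis (AgBF4, aqueous acetone; the allyl cation has two equal CH2 ends) should give 36.

**Further compounds**

F1 | step 14 | (2S,3R)-2-{[(1S,2R,5S)-5-methyl-2-(propan-2-yl)cyclohexyl]oxy}-5-oxooxolane-3-carbaldehyde | O=C[C@H]1CC(=O)O[C@@H]1O[C@H]2C[C@@H](C)CC[C@@H]2C(C)C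
F2 | step 14 | C8 alcohol from 18 and F1 (8α-OH, menthyl lactone acetal intact) | C=C[C@](C=C(C)C)(CO[Si](C)(C)C(C)(C)C)C[C@H](O)[C@H]1CC(=O)O[C@@H]1O[C@H]2C[C@@H](C)CC[C@@H]2C(C)C
F3 | step 14 | triethylsilyl ether of F2 | C=C[C@](C=C(C)C)(CO[Si](C)(C)C(C)(C)C)C[C@H](O[Si](CC)(CC)CC)[C@H]1CC(=O)O[C@@H]1O[C@H]2C[C@@H](C)CC[C@@H]2C(C)C
F4 | step 14 | open-chain aldehyde methyl ester (C6 formyl, C8 triethylsilyl ether, C12 methyl ester) | C=C[C@](C=C(C)C)(CO[Si](C)(C)C(C)(C)C)C[C@H](O[Si](CC)(CC)CC)[C@H](C=O)CC(=O)OC
F5 | step 14 | methyl ester of hydroxy acid 21 | C=C[C@]1(CO[Si](C)(C)C(C)(C)C)C[C@H](O[Si](CC)(CC)CC)[C@@H](CC(=O)OC)[C@H](O)[C@H]1C(=C)C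
F6 | step 11 | (2S,3R)-3-ethenyl-5-oxooxolan-2-yl acetate (trans) | C=C[C@H]1CC(=O)O[C@@H]1OC(C)=O
F7 | step 11 | (2S,3R)-3-formyl-5-oxooxolan-2-yl acetate (trans) | O=C[C@H]1CC(=O)O[C@@H]1OC(C)=O
F8 | step 11 | 8α-acetoxy-14-(tert-butyldimethylsilyloxy)-13-norelema-1,3-dien-12,6α-olide | C=C[C@]1(CO[Si](C)(C)C(C)(C)C)C[C@H](OC(C)=O)[C@H]2CC(=O)O[C@@H]2[C@H]1C(=C)C
F9 | step 11 | 8α-hydroxy-14-(tert-butyldimethylsilyloxy)-13-norelema-1,3-dien-12,6α-olide | C=C[C@]1(CO[Si](C)(C)C(C)(C)C)C[C@H](O)[C@H]2CC(=O)O[C@@H]2[C@H]1C(=C)C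
F10 | step 22 | 15-chloro derivative of 35 | C=C[C@]1(CO[Si](C)(C)C(C)(C)C)C[C@H](OC(=O)/C(=C\C)CO[Si](C)(C)C(C)(C)C)[C@H]2C(=C)C(=O)O[C@@H]2[C@H]1C(=C)CCl
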